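**Retrosynthetic overview**
1. The tetrahydrofuran ring (C6–O–C9) and the C10–Br bond are formed last, by transannular 5-exo bromoetherification of a 2,8-trans oxocene that carries the C6 carbinol and the E-enyne.
2. The E-enyne comes from an allyl carbinol (cross-metathesis, then Colvin homologation); C6 is set by chelation-controlled allylation of an oxocene-2-carbaldehyde.
3. The oxocene ring (C9=C10) is formed first, by ring-closing metathesis of an acyclic bis-allyl ether aldehyde.
4. Key C7–C8 bond: the α-carbon of an α-alkoxyacetaldehyde is used as an enolonium equivalent (oxidised enamine) and joined to the nucleophilic terminus of allyltrimethylsilane, two normally nucleophilic carbons, with catalyst control of C7.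
5. The alkoxyacetaldehyde comes from an anti bromohydrin (C12–Br, C13–O), made from pent-4-enal by α-bromination and Cornforth-selective ethyl addition, then carbenoid O–H insertion and ester reduction.

Assumption and locants: a telescoped sequence whose intermediate is not isolated counts as one step; locants follow the chain HC1≡C2–C3H=C4H–C5H2–C6–C7–C8H2–C9–C10–C11H2–C12–C13–C14H2–C15H3 (O on C6, C7, C9, C13; Br on C10, C12).

**Route**

Step 1
Reactants: 1 pent-4-enal; 2 ethylmagnesium bromide
Product: 4 (3R,4S)-4-bromohept-6-en-3-ol, via (S)-2-bromopent-4-enal 3 (not isolated)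
Conditions: (2R,5R)-2,5-diphenylpyrrolidine (20 mol %), PhCO2H (20 mol %), 4,4-dibromo-2,6-di-tert-butylcyclohexa-2,5-dien-1-one, CH2Cl2/pentane, −40 °C; cold silica plug; then 2 (3 equiv), Et2O, −78 °C; H2O quench
Reagents that add atoms: 4,4-dibromo-2,6-di-tert-butylcyclohexa-2,5-dien-1-one, O=C1C(C(C)(C)C)=CC(Br)(Br)C=C1C(C)(C)C
Why: Enamine-mediated organocatalytic α-bromination (the C2-symmetric amine blocks one enamine face to give (S)-3; the mirror-image amine would give its antipode) followed by Cornforth/polar Felkin–Anh-controlled Grignard addition anti to the C–Br bond sets C12 (S) and C13 (R) as the anti bromohydrin.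

Step 2
Reactants: 4 (3R,4S)-4-bromohept-6-en-3-ol; 5 ethyl diazoacetate
Product: 6 ethyl 2-{[(3R,4S)-4-bromohept-6-en-3-yl]oxy}acetate
Conditions: Rh2(OAc)4 (1 mol %), CH2Cl2, 25 °C, slow addition of 5
Reagents that add atoms: none
Why: Rhodium-carbenoid O–H insertion etherifies the hindered secondary alcohol under neutral conditions, so the bromohydrin cannot close to an epoxide as it would under Williamson conditions, and no stereocenter is touched.

Step 3
Reactants: 6 ethyl 2-{[(3R,4S)-4-bromohept-6-en-3-yl]oxy}acetate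
Product: 7 2-{[(3R,4S)-4-bromohept-6-en-3-yl]oxy}acetaldehyde
Conditions: iBu2AlH (1.1 equiv), CH2Cl2, −78 °C; H2O work-up; used crude
Reagents that add atoms: none
Why: Partial ester reduction with iBu2AlH: the chelated tetrahedral aluminium hemiacetal of an α-alkoxy ester survives at −78 °C and releases the aldehyde only on work-up, leaving the secondary bromide and the alkene untouched.

Step 4
Reactants: 7 2-{[(3R,4S)-4-bromohept-6-en-3-yl]oxy}acetaldehyde; 8 allyltrimethylsilane
Product: 9 (2S)-2-{[(3R,4S)-4-bromohept-6-en-3-yl]oxy}pent-4-enal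
Conditions: (2R,5R)-5-benzyl-2-tert-butyl-3-methylimidazolidin-4-one·TFA (20 mol %), (NH4)2Ce(NO3)6 (2.5 equiv), NaHCO3, H2O (2 equiv), 8 (2.5 equiv), DME, −20 °C
Reagents that add atoms: none
Why: Proposed new method: organo-SOMO α-allylation applied to an α-alkoxyacetaldehyde — the imidazolidinone condenses to the E-enamine, one-electron oxidation by the tetravalent cerium salt gives a 3π-electron radical cation that is an enolonium equivalent (the normally nucleophilic α-carbon C7 becomes the electrophile), the nucleophilic CH2 terminus of allyltrimethylsilane (C8) adds to it, and a second oxidation with loss of the silyl group gives the α-allyl aldehyde, the benzyl and tert-butyl groups of the catalyst leaving only the Si face of C7 open so that C7 is set as S under catalyst control (the antipodal catalyst would give the C7 epimer) while the ether oxygen lowers the enamine oxidation potential; the closest known reaction type is the enantioselective SOMO-catalysed α-allylation of simple aliphatic aldehydes with allylsilanes.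

Step 5
Reactants: 9 (2S)-2-{[(3R,4S)-4-bromohept-6-en-3-yl]oxy}pent-4-enal
Product: 10 (2S,4Z,7S,8R)-7-bromo-8-ethyl-3,6,7,8-tetrahydro-2H-oxocine-2-carbaldehyde
Conditions: second-generation Grubbs catalyst (5 mol %), CH2Cl2 (0.003 M), 40 °C
Reagents that add atoms: none
Why: Ring-closing olefin metathesis: the two allyl groups are the only alkenes, both ether carbons are branched so the chain folds, the eight-membered ring enforces the Z alkene, and C7 is not enolised under the neutral conditions.

Step 6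
Reactants: 10 (2S,4Z,7S,8R)-7-bromo-8-ethyl-3,6,7,8-tetrahydro-2H-oxocine-2-carbaldehyde; 11 allyltributylstannane
Product: 12 (1S)-1-[(2S,4Z,7S,8R)-7-bromo-8-ethyl-3,6,7,8-tetrahydro-2H-oxocin-2-yl]but-3-en-1-ol
Conditions: MgBr2·OEt2 (2.5 equiv), CH2Cl2, −78 → −20 °C; H2O work-up
Reagents that add atoms: none
Why: Keck chelation-controlled allylation: MgBr2 bridges the aldehyde and ring oxygens and the allylstannane attacks the Cram chelate from the face opposite ring carbon C8, giving the syn (6S,7S) alcohol.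

Step 7
Reactants: 12 (1S)-1-[(2S,4Z,7S,8R)-7-bromo-8-ethyl-3,6,7,8-tetrahydro-2H-oxocin-2-yl]but-3-en-1-ol; 13 (E)-but-2-enal
Product: 14 (2E,5S)-5-[(2S,4Z,7S,8R)-7-bromo-8-ethyl-3,6,7,8-tetrahydro-2H-oxocin-2-yl]-5-hydroxypent-2-enal
Conditions: second-generation Hoveyda–Grubbs catalyst (5 mol %), 13 (5 equiv), CH2Cl2, 40 °C
Reagents that add atoms: none
Why: Olefin cross-metathesis of the terminal alkene with crotonaldehyde gives the E-enal under thermodynamic control, while the ring Z-alkene, disubstituted and flanked by branched carbons, reacts much more slowly.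

Step 8
Reactants: 14 (2E,5S)-5-[(2S,4Z,7S,8R)-7-bromo-8-ethyl-3,6,7,8-tetrahydro-2H-oxocin-2-yl]-5-hydroxypent-2-enal; 15 trimethylsilyldiazomethane
Product: 16 (1S,3E)-1-[(2S,4Z,7S,8R)-7-bromo-8-ethyl-3,6,7,8-tetrahydro-2H-oxocin-2-yl]hex-3-en-5-yn-1-ol
Conditions: 15, LiN(iPr)2 (2.5 equiv), THF, −78 °C; then 14, −78 → 0 °C; H2O
Reagents that add atoms: none
Why: Colvin homologation (Colvin rearrangement): lithiated trimethylsilyldiazomethane adds to the aldehyde, Peterson-type loss of silanolate and then of N2 gives an alkylidene carbene whose 1,2-hydride shift delivers the terminal alkyne with the E-alkene intact, the extra base only deprotonating the hydroxyl reversibly.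

Step 9
Reactants: 16 (1S,3E)-1-[(2S,4Z,7S,8R)-7-bromo-8-ethyl-3,6,7,8-tetrahydro-2H-oxocin-2-yl]hex-3-en-5-yn-1-ol
Product: 17 (1S,3R,4S,6S,7S,9S)-4,6-dibromo-3-ethyl-9-[(2E)-pent-2-en-4-yn-1-yl]-2,8-dioxabicyclo[5.2.1]decane
Conditions: N-bromosuccinimide (1.05 equiv), CH2Cl2, −40 → 0 °C, dark
Reagents that add atoms: N-bromosuccinimide, O=C1CCC(=O)N1Br
Why: Transannular 5-exo bromoetherification: the C6 hydroxyl can reach only the face of C9 syn to its anchor at C7, so the bromonium ion is opened anti with O–C9 on that face and Br on C10 on the opposite face, which fixes C9 (S) and C10 (S) from the Z geometry and the existing C7 center, the conjugated enyne being less nucleophilic than the ring alkene that carries an internal nucleophile.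

**Compound list**
1 | pent-4-enal | C=CCCC=O | starting material
2 | ethylmagnesium bromide | CC[Mg]Br | starting material
3 | (S)-2-bromopent-4-enal | O=C[C@@H](Br)CC=C | intermediate
4 | (3R,4S)-4-bromohept-6-en-3-ol | CC[C@@H](O)[C@@H](Br)CC=C | intermediate
5 | ethyl diazoacetate | CCOC(=O)C=[N+]=[N-] | starting material
6 | ethyl 2-{[(3R,4S)-4-bromohept-6-en-3-yl]oxy}acetate | CCOC(=O)CO[C@H](CC)[C@@H](Br)CC=C | intermediate
7 | 2-{[(3R,4S)-4-bromohept-6-en-3-yl]oxy}acetaldehyde | O=CCO[C@H](CC)[C@@H](Br)CC=C | intermediate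
8 | allyltrimethylsilane | C=CC[Si](C)(C)C | starting material
9 | (2S)-2-{[(3R,4S)-4-bromohept-6-en-3-yl]oxy}pent-4-enal | O=C[C@H](CC=C)O[C@H](CC)[C@@H](Br)CC=C | intermediate
10 | (2S,4Z,7S,8R)-7-bromo-8-ethyl-3,6,7,8-tetrahydro-2H-oxocine-2-carbaldehyde | O=C[C@@H]1C/C=C\C[C@H](Br)[C@@H](CC)O1 | intermediate
11 | allyltributylstannane | C=CC[Sn](CCCC)(CCCC)CCCC | starting material
12 | (1S)-1-[(2S,4Z,7S,8R)-7-bromo-8-ethyl-3,6,7,8-tetrahydro-2H-oxocin-2-yl]but-3-en-1-ol | C=CC[C@H](O)[C@@H]1C/C=C\C[C@H](Br)[C@@H](CC)O1 | intermediate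
13 | (E)-but-2-enal | C/C=C/C=O | starting material
14 | (2E,5S)-5-[(2S,4Z,7S,8R)-7-bromo-8-ethyl-3,6,7,8-tetrahydro-2H-oxocin-2-yl]-5-hydroxypent-2-enal | O=C/C=C/C[C@H](O)[C@@H]1C/C=C\C[C@H](Br)[C@@H](CC)O1 | intermediate
15 | trimethylsilyldiazomethane | C[Si](C)(C)C=[N+]=[N-] | starting material
16 | (1S,3E)-1-[(2S,4Z,7S,8R)-7-bromo-8-ethyl-3,6,7,8-tetrahydro-2H-oxocin-2-yl]hex-3-en-5-yn-1-ol | C#C/C=C/C[C@H](O)[C@@H]1C/C=C\C[C@H](Br)[C@@H](CC)O1 | intermediate
17 | (1S,3R,4S,6S,7S,9S)-4,6-dibromo-3-ethyl-9-[(2E)-pent-2-en-4-yn-1-yl]-2,8-dioxabicyclo[5.2.1]decane | C#C/C=C/C[C@@H]1O[C@H]2C[C@@H]1O[C@H](CC)[C@@H](Br)C[C@@H]2Br | target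

**Totals**
Total step count: 9. Longest linear sequence: 9 steps (1 → 17), with no protecting groups.

**Three steps most likely to fail**

Step 4 (oxidative α-allylation). The oxygen-stabilised radical cation may be too weakly electrophilic or may be over-oxidised. The fallback sets out from 6 and comes back at 9. Ester 6 is saponified (LiOH, THF/H2O, 0 °C) to 2-{[(3R,4S)-4-bromohept-6-en-3-yl]oxy}acetic acid F1. F1 is coupled (pivaloyl chloride, Et3N; then the lithium salt of (R)-4-benzyl-1,3-oxazolidin-2-one) to (4R)-4-benzyl-3-(2-{[(3R,4S)-4-bromohept-6-en-3-yl]oxy}acetyl)-1,3-oxazolidin-2-one F2. Its chelated sodium Z-enolate (NaN(SiMe3)2, THF, −78 °C) is alkylated with allyl iodide on the face away from the benzyl group to give (4R)-4-benzyl-3-[(2S)-2-{[(3R,4S)-4-bromohept-6-en-3-yl]oxy}pent-4-enoyl]-1,3-oxazolidin-2-one F3. LiBH4 (THF, 0 °C) releases the auxiliary and gives (2S)-2-{[(3R,4S)-4-bromohept-6-en-3-yl]oxy}pent-4-en-1-ol F4, and Dess–Martin oxidation returns aldehyde 9.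

Step 5 (ring-closing metathesis of the free aldehyde). The chain may not fold well enough and may oligomerise. The fallback sets out from 9 and comes back at 10. Aldehyde 9 is converted (HC(OMe)3, pyridinium tosylate, MeOH) into (3R,4S)-4-bromo-3-{[(2S)-1,1-dimethoxypent-4-en-2-yl]oxy}hept-6-ene F5, in which two C–O bonds flank C7 and their gauche preference towards the ether oxygen pre-organises the diene. Ring-closing metathesis then gives (2S,4Z,7S,8R)-7-bromo-2-(dimethoxymethyl)-8-ethyl-3,6,7,8-tetrahydro-2H-oxocine F6, and mild hydrolysis (aqueous TFA, CH2Cl2, 0 °C) liberates 10.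

Step 9 (bromoetherification in the presence of the enyne). Possible failures are bromination of the enyne, 6-endo closure, or participation of the ring oxygen. The fallback sets out from 12 and comes back at 17. The order of ring formation and side-chain construction is reversed: 12, whose only alkene with a 5-exo hydroxyl is the ring alkene, is treated with N-bromosuccinimide to give (1S,3R,4S,6S,7S,9S)-4,6-dibromo-3-ethyl-9-(prop-2-en-1-yl)-2,8-dioxabicyclo[5.2.1]decane F7. Cross-metathesis of F7 with 13 gives (2E)-4-[(1S,3R,4S,6S,7S,9S)-4,6-dibromo-3-ethyl-2,8-dioxabicyclo[5.2.1]decan-9-yl]but-2-enal F8, which no longer contains a ring alkene, and Colvin homologation with 15 gives 17.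

**Further compounds**
F1 | step 4 | 2-{[(3R,4S)-4-bromohept-6-en-3-yl]oxy}acetic acid | OC(=O)CO[C@H](CC)[C@@H](Br)CC=C
F2 | step 4 | (4R)-4-benzyl-3-(2-{[(3R,4S)-4-bromohept-6-en-3-yl]oxy}acetyl)-1,3-oxazolidin-2-one | O=C(CO[C@H](CC)[C@@H](Br)CC=C)N1[C@H](Cc2ccccc2)COC1=O
F3 | step 4 | (4R)-4-benzyl-3-[(2S)-2-{[(3R,4S)-4-bromohept-6-en-3-yl]oxy}pent-4-enoyl]-1,3-oxazolidin-2-one | O=C([C@H](CC=C)O[C@H](CC)[C@@H](Br)CC=C)N1[C@H](Cc2ccccc2)COC1=O
F4 | step 4 | (2S)-2-{[(3R,4S)-4-bromohept-6-en-3-yl]oxy}pent-4-en-1-ol | OC[C@H](CC=C)O[C@H](CC)[C@@H](Br)CC=C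
F5 | step 5 | (3R,4S)-4-bromo-3-{[(2S)-1,1-dimethoxypent-4-en-2-yl]oxy}hept-6-ene | COC(OC)[C@H](CC=C)O[C@H](CC)[C@@H](Br)CC=C
F6 | step 5 | (2S,4Z,7S,8R)-7-bromo-2-(dimethoxymethyl)-8-ethyl-3,6,7,8-tetrahydro-2H-oxocine | COC(OC)[C@@H]1C/C=C\C[C@H](Br)[C@@H](CC)O1
F7 | step 9 | (1S,3R,4S,6S,7S,9S)-4,6-dibromo-3-ethyl-9-(prop-2-en-1-yl)-2,8-dioxabicyclo[5.2.1]decane | C=CC[C@@H]1O[C@H]2C[C@@H]1O[C@H](CC)[C@@H](Br)C[C@@H]2Br
F8 | step 9 | (2E)-4-[(1S,3R,4S,6S,7S,9S)-4,6-dibromo-3-ethyl-2,8-dioxabicyclo[5.2.1]decan-9-yl]but-2-enal | O=C/C=C/C[C@@H]1O[C@H]2C[C@@H]1O[C@H](CC)[C@@H](Br)C[C@@H]2Br
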